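I wanted the tris adduct at the end.

| flask | starting material | reagent | remark | time |
|---|---|---|---|---|
| maple | 0.22 M | 0.20 M | run made earlier |  |
| ash | 0.22 M | 0.46 M | run made earlier |  |
| birch | 0.22 M | 0.78 M | run made earlier |  |
| north-west | 0.22 M | 0.220 M |  | 8.0 h |
| north-east | 0.22 M | 0.550 M |  | 8.0 h |
| east | 0.22 M | 0.880 M |  | 8.0 h |

| run | time / h | tris adduct / % | double product / % |
|---|---|---|---|
| maple | 1.00 | 0.5 | 1.2 |
| maple | 2.50 | 0.6 | 2.3 |
| maple | 3.00 | 1.1 | 1.7 |
| maple | 5.00 | 2.5 | 3.1 |
| maple | 6.00 | 3.4 | 2.7 |
| ash | 0.500 | 0 | 0.4 |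
| ash | 1.33 | 1.7 | 2.7 |
| ash | 2.50 | 6.1 | 4.6 |
| ash | 4.00 | 11.8 | 5.2 |
| ash | 6.00 | 18.5 | 5.8 |
| birch | 0.417 | 1.0 | 1.1 |
| birch | 0.833 | 2.2 | 3.1 |
| birch | 1.50 | 8.7 | 4.9 |
| birch | 3.00 | 22.0 | 6.4 |
| birch | 6.00 | 41.0 | 4.3 |

(standard deviation of a reading: 0.3 percentage points)

- the earlier runs were read with a standard deviation of 0.3 percentage points

- how much tris adduct is there at the end, in percent of the starting material charged: for each flask in turn (north-west, north-east, east)

I started at the low end. In maple at 6.00 h the tris adduct read 3.4 %. The runs seemed to grow with time and with the reagent charge squared, so I divided that reading by both and got 0.142 M⁻² h⁻¹. But this straight line promised 51.8 % in birch at 6.00 h, more than the 41.0 % read there.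

The stock of starting material is finite, so the line had to bend. I joined the two ends with a decay: the fraction turned into tris adduct is one minus the exponential of minus a constant, times the reagent charge squared, times the time. That makes the constant times the charge squared an apparent pseudo-first-order constant. Birch gave 0.145 M⁻² h⁻¹, and I called this the squared-reagent constant.

Was it real? Maple, read through the same curve, gave 0.144 M⁻² h⁻¹, but that reading had already gone into joining the two ends, so this agreement was no check. Ash, which I had not used yet, gave 0.161 M⁻² h⁻¹, and I kept that gap as my doubt.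

A second doubt was that reagent falls during a run, while the constant uses its charge. Yet north-west's charge of 0.220 M stands close to maple's 0.20 M, and east's 0.880 M close to birch's 0.78 M. Those runs had carried that fall up to 6.00 h, so I accepted the constant.

For 8.0 h I reckoned 5.44 %, 29.5 % and 59.2 %. The forecast also held that the rate “scales roughly with reagent squared”. It gave 5.5 %, 27 % and 51 %, lower than mine in north-east and east.

The flasks gave 5.48 %, 31.6 % and 55.7 %, and the forecast held.

starting material + reagent → single product (k = 1.15 M⁻¹ h⁻¹); reagent + double product → over-reaction product (k = 0.764 M⁻¹ h⁻¹); reagent + double product → tris adduct (k = 3.23 M⁻¹ h⁻¹); reagent + single product → double product (k = 0.411 M⁻¹ h⁻¹) Read back from these results, the squared-reagent constant was 0.146 M⁻² h⁻¹ in north-west and 0.131 M⁻² h⁻¹ in east, against my 0.145 M⁻² h⁻¹. At 1.80 h in north-west the single product was made 6.67 times faster than it was used up. At 8.00 h that flask held 51.0 % single product against 5.48 % tris adduct.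

The runs were generated by integration for substances that don't exist, and the scatter is random.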